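## Structural features

- The target is a flavone. Ring A is C4a, C5, C6, C7, C8, C8a; ring C is O1, C2, C3, C4, C4a, C8a; ring B, a 3,5-dihydroxy-4-methoxyphenyl group, sits on C2. Chromone numbering is used for these atoms throughout, also in the precursors.
- Ring A is fully substituted: OH on C5, OMe on C6, OH on C7, OMe on C8, the ring oxygen on C8a, and carbon only on C4a.
- There is no stereocentre and no stereogenic axis, so the problem is one of constitution only.
- The real difficulty is this pentaoxygenated ring A with alternating free and methylated oxygens. A route that starts from a benzene ring must differentiate five oxygens one by one.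
- The key step exploits two features. The triad C6(OMe)–C7(OH)–C8(OMe) is mirror-symmetric and is the bis-enol form of 1,3-dimethoxypropan-2-one. C5 and C8a, the two neighbours of C4a, are both at the carboxylic acid oxidation level, so C4a is a masked malonyl carbon.
- Fragile points: the electron-rich free polyphenol is air-sensitive in base, the 4-pyrone ring can be opened by nucleophiles at C2, and three aryl methyl ethers must survive the final deprotection. The ring B hydroxyls are therefore carried as benzyl ethers.

## Logic of the disconnections

**12 ⇒ 11.** The two benzyl–oxygen bonds on ring B are cut. This is a protecting-group operation. The forward step must remove benzyl without touching three methyl ethers or the C2=C3 bond.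

**11 ⇒ 8 + 9 (key disconnection).** The bonds C8–C8a and C5–C6 are cut, which removes ring A altogether. In one sentence: ring A is created by twofold C-acylation of the symmetric ketone 9 on a preformed 2-aryl-4-pyrone 8 that carries an ester carbon (C5) on C4a and a leaving group on C8a.
- Gain: all five oxygens of ring A arrive in their final state (5-OH and 7-OH free, 6-OMe and 8-OMe in place). No phenol is ever differentiated, and the symmetry of 9 removes any regiochemical question.
- Demand: the enolate of 9 must attack C8a rather than C2, and the second α-carbon must acylate at C5 through carbon.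

**8 ⇒ 7.** The O1–C8a bond is cut. The forward step is an intramolecular oxa-Michael addition–elimination of the diketone enol on a ketene dithioacetal. It must close on the dithioacetal carbon and not on the ester.

**7 ⇒ 4 + 6.** The C2–C3 bond is cut (aroyl carbon to methyl ketone carbon). This separates ring B from the C3–C4–C4a–C5–C8a unit. The forward step must be a C-selective acylation of a methyl ketone.

**6 ⇒ 5.** The C4a=C8a bond is cut; carbon disulfide supplies C8a and iodomethane the two S-methyl groups. This installs the acid oxidation level and the leaving group at C8a in one operation from a bulk β-keto ester.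

**4 ⇒ 3 ⇒ 2 ⇒ 1.** These are functional-group changes on ring B: acid chloride from acid, acid from methyl ester, benzyl ethers from the purchasable diphenol 1.

## Other disconnections considered

**Alternative 1: Baker–Venkataraman route (the first that comes to mind).**
- Cut: O1–C2 and C2–C3.
- Forward key step: the acetophenone 1-[4,6-bis(benzyloxy)-2-hydroxy-3,5-dimethoxyphenyl]ethanone A1 would be O-aroylated with 4 and rearranged by base to the 1,3-diketone A2, then cyclodehydrated.
- Why not: the difficulty is only moved into A1, a hexasubstituted benzene with five differentiated oxygens. A1 would need several oxidation and selective protection steps from any purchasable arene. The chosen plan makes ring A from a symmetric three-carbon ketone and differentiates nothing.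

**Alternative 2: squarate ring expansion with 6π electrocyclization.**
- Cut: C8–C8a (addition of a 6-metallated 2-aryl-4-pyrone to dimethyl squarate) and C4a–C5 (ring closure).
- Forward key step: thermolysis of the racemic 4-hydroxycyclobutenone A3 would give a dienylketene by four-electron ring opening, then ring A by six-electron electrocyclization and tautomerization, ending in the hydroquinone A4.
- Why not: the mechanism places the ketene-derived and carbinol oxygens para to each other (C5 and C8) and the two squarate alkoxy groups on C6 and C7. The target needs OMe on C6 but OH on C7. That requires an unsymmetrical dialkoxy squarate, and two alkoxy groups of similar donor strength give no basis for regioselective addition. An extra methylation at C8 and metalation of a pyrone next to oxygen add steps.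

**Alternative 3: aryne insertion.**
- Cut: C4–C4a and O1–C8a.
- Forward key step: the tetraoxygenated aryne released by fluoride from the silyl triflate A5 would take up the enol oxygen and the ester carbon of the β-keto ester A6 to close ring C.
- Why not: both carbons beside the triple bond (C5 and C8) carry alkoxy groups of nearly equal inductive pull, so the side of addition has no control element. β-Keto ester enolates are also expected to add to arynes through carbon (acyl-alkylation) rather than oxygen. A5 is itself a hexasubstituted benzene, harder to make than ring A.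

Key step: step 6

Remark: compounds 1, 5 and 9 and all reagents are taken as purchasable; the target is achiral, and the only stereogenic carbon on the route (in 10, racemic) is planarized on aromatization.

## Route

**Step 1**
Reactants: 1 methyl 3,5-dihydroxy-4-methoxybenzoate
Product: 2 methyl 3,5-bis(benzyloxy)-4-methoxybenzoate
Conditions: BnBr (2.3 equiv), K2CO3, DMF, 60 °C
Reagents that add atoms: benzyl bromide, BrCc1ccccc1
Why: Williamson ether synthesis on both phenoxides; the ester is inert. Benzyl is chosen because its hydrogenolysis at the end leaves the three methyl ethers untouched.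

**Step 2**
Reactants: 2 methyl 3,5-bis(benzyloxy)-4-methoxybenzoate
Product: 3 3,5-bis(benzyloxy)-4-methoxybenzoic acid
Conditions: LiOH, THF/MeOH/H2O, 50 °C; then 1 M HCl
Reagents that add atoms: lithium hydroxide, [Li+].[OH-]
Why: Saponification of an aryl methyl ester by acyl–oxygen cleavage; benzyl and methyl ethers are stable to hydroxide.

**Step 3**
Reactants: 3 3,5-bis(benzyloxy)-4-methoxybenzoic acid
Product: 4 3,5-bis(benzyloxy)-4-methoxybenzoyl chloride
Conditions: (COCl)2, DMF (cat.), CH2Cl2, 0 °C to rt; used crude
Reagents that add atoms: oxalyl chloride, O=C(Cl)C(=O)Cl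
Why: Acid chloride formation through the Vilsmeier-type chloroiminium catalyst; aryl ethers are unaffected and all by-products are gases.

**Step 4**
Reactants: 5 methyl acetoacetate
Product: 6 methyl 2-[bis(methylsulfanyl)methylidene]-3-oxobutanoate
Conditions: K2CO3, CS2, DMF, 0 °C to rt; then MeI (2.2 equiv), rt
Reagents that add atoms: carbon disulfide, S=C=S; iodomethane, CI
Why: Dithiocarboxylation of the active methylene followed by double S-methylation, the standard preparation of α-oxo ketene dithioacetals from 1,3-dicarbonyl compounds. The CS2 carbon becomes C8a at the acid oxidation level with a built-in leaving group.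

**Step 5**
Reactants: 4 3,5-bis(benzyloxy)-4-methoxybenzoyl chloride; 6 methyl 2-[bis(methylsulfanyl)methylidene]-3-oxobutanoate
Product: 8 methyl 6-[3,5-bis(benzyloxy)-4-methoxyphenyl]-2-(methylsulfanyl)-4-oxo-4H-pyran-3-carboxylate, via open-chain 1,3-diketone 7 (not isolated)
Conditions: MgBr2·OEt2, i-Pr2NEt, CH2Cl2, 0 °C to rt; aq. NH4Cl; then p-TsOH·H2O (cat.), toluene, 80 °C, N2 sweep
Reagents that add atoms: none
Why: Soft enolization gives the magnesium enolate of the only enolizable position of 6, the acetyl CH3, which is C-acylated by 4 (crossed Claisen-type acylation) to 7. The aryl-side enol oxygen of 7 then adds 6-endo-trig to the push–pull dithioacetal carbon and loses methanethiol (oxa-Michael addition–elimination), as in the known closure of 2-(methylsulfanyl)chromones; the aromatic 4-pyrone is favoured over closure on the ester.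

**Step 6**
Reactants: 8 methyl 6-[3,5-bis(benzyloxy)-4-methoxyphenyl]-2-(methylsulfanyl)-4-oxo-4H-pyran-3-carboxylate; 9 1,3-dimethoxypropan-2-one
Product: 11 2-[3,5-bis(benzyloxy)-4-methoxyphenyl]-5,7-dihydroxy-6,8-dimethoxy-4H-chromen-4-one, via pyrone ketone adduct 10 (not isolated)
Conditions: 9 (1.2 equiv), LiN(SiMe3)2 (1.2 equiv), THF, −78 °C; add 8, then LiN(SiMe3)2 (1.2 equiv), −78 to 0 °C; then KOt-Bu (2.0 equiv), 0 to 45 °C; 1 M HCl work-up
Reagents that add atoms: none
Why: Proposed new method: the lithium enolate of 9 should add through carbon to C8a of 8, the β-carbon shared by the ring ketone and the ester, and expel methanethiolate (addition–elimination) to give 10; its second α-carbon (C6), deprotonated in equilibrium under KOt-Bu, should then attack the ester carbonyl C5 (Dieckmann-type Claisen condensation), lose methoxide and tautomerize twice to the resorcinol ring A of 11. The closest known reaction types are the Michael–Dieckmann resorcinol synthesis from 3-oxoglutarate anions and alkynoates, the dimedone-type Michael–Claisen annulation, and displacement of 2-sulfanyl groups on chromones and 4-pyrones by nucleophiles; new is their combination on a 2-sulfanyl-4-pyrone-3-carboxylate with a ketone activated only by two methoxy groups. Ring A closes in a 6-(enolendo)-exo-trig acylation that is geometrically enforced, because C8 and the ester are held cis on the C4a=C8a bond of the pyrone. No stereocentre is created in the product: the transient CH(OMe) carbon of 10 becomes planar on aromatization. Attack at C8a rather than C2 is expected because C8a is activated by two acceptors and carries the leaving group, while C2 is deactivated by the electron-rich aryl group; a ring-opened adduct (loss of the O1 enolate instead of thiolate) can only reclose on the same carbon with loss of thiolate. No regiocontrol of the annulation is needed, since 9 is mirror-symmetric: whichever α-carbon attacks first, the methoxy groups end on C6 and C8 and the ketone oxygen on C7. O-acylation of the C7 enolate at C5 (a fused 2-pyranone) is reversible under alkoxide, and aldol attack on the C4 carbonyl would give a bridged adduct that cannot aromatize, so the aromatic phenoxide is the thermodynamic sink.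

**Step 7**
Reactants: 11 2-[3,5-bis(benzyloxy)-4-methoxyphenyl]-5,7-dihydroxy-6,8-dimethoxy-4H-chromen-4-one
Product: 12 2-(3,5-dihydroxy-4-methoxyphenyl)-5,7-dihydroxy-6,8-dimethoxy-4H-chromen-4-one (CNP0185233.0)
Conditions: H2 (1 atm), 10% Pd/C, EtOAc/MeOH, rt
Reagents that add atoms: none
Why: Heterogeneous hydrogenolysis of benzyl aryl ethers. The aryl methyl ethers are inert, and the C2=C3 bond of the γ-pyrone should not be reduced at ambient pressure and temperature.

## Compound list

1 | methyl 3,5-dihydroxy-4-methoxybenzoate | COC(=O)c1cc(O)c(OC)c(O)c1 | starting material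
2 | methyl 3,5-bis(benzyloxy)-4-methoxybenzoate | COC(=O)c1cc(OCc2ccccc2)c(OC)c(OCc2ccccc2)c1 | intermediate
3 | 3,5-bis(benzyloxy)-4-methoxybenzoic acid | OC(=O)c1cc(OCc2ccccc2)c(OC)c(OCc2ccccc2)c1 | intermediate
4 | 3,5-bis(benzyloxy)-4-methoxybenzoyl chloride | ClC(=O)c1cc(OCc2ccccc2)c(OC)c(OCc2ccccc2)c1 | intermediate
5 | methyl acetoacetate | COC(=O)CC(C)=O | starting material
6 | methyl 2-[bis(methylsulfanyl)methylidene]-3-oxobutanoate | CC(=O)C(C(=O)OC)=C(SC)SC | intermediate
7 | methyl 2-[bis(methylsulfanyl)methylidene]-5-[3,5-bis(benzyloxy)-4-methoxyphenyl]-3,5-dioxopentanoate | COC(=O)C(C(=O)CC(=O)c1cc(OCc2ccccc2)c(OC)c(OCc2ccccc2)c1)=C(SC)SC | intermediate (not isolated)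
8 | methyl 6-[3,5-bis(benzyloxy)-4-methoxyphenyl]-2-(methylsulfanyl)-4-oxo-4H-pyran-3-carboxylate | COC(=O)C1=C(SC)OC(c2cc(OCc3ccccc3)c(OC)c(OCc3ccccc3)c2)=CC1=O | intermediate
9 | 1,3-dimethoxypropan-2-one | COCC(=O)COC | starting material
10 | methyl 6-[3,5-bis(benzyloxy)-4-methoxyphenyl]-2-(1,3-dimethoxy-2-oxopropyl)-4-oxo-4H-pyran-3-carboxylate (racemic) | COCC(=O)C(OC)C1=C(C(=O)OC)C(=O)C=C(c2cc(OCc3ccccc3)c(OC)c(OCc3ccccc3)c2)O1 | intermediate (not isolated)
11 | 2-[3,5-bis(benzyloxy)-4-methoxyphenyl]-5,7-dihydroxy-6,8-dimethoxy-4H-chromen-4-one | COc1c(OCc2ccccc2)cc(-c2cc(=O)c3c(O)c(OC)c(O)c(OC)c3o2)cc1OCc1ccccc1 | intermediate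
12 | 2-(3,5-dihydroxy-4-methoxyphenyl)-5,7-dihydroxy-6,8-dimethoxy-4H-chromen-4-one | COc1c(O)cc(-c2cc(=O)c3c(O)c(OC)c(O)c(OC)c3o2)cc1O | target

## Step count and least certain steps

Total steps: 7. Longest linear sequence: 6 (steps 1, 2, 3, 5, 6, 7); step 4 is a one-step side branch.

**Step 6 (key step, proposed new method).**
- What may go wrong: the second acylation may derail into O-acylation (lactonization of the C7 enolate onto C5). Alkoxide may cleave the methoxyacetyl unit from the adduct by retro-Claisen reaction. The enolate may attack C2 and open the pyrone. Liberated thiolate may demethylate the ester before ring closure.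
- Fallback (known chemistry, from 4, rejoining at 11):
  - The lithium polyanion of purchasable 1-(2,4,6-trihydroxyphenyl)ethanone (LiN(SiMe3)2, THF, −78 °C to rt) is C-aroylated with 4 to give 1-[3,5-bis(benzyloxy)-4-methoxyphenyl]-3-(2,4,6-trihydroxyphenyl)propane-1,3-dione F1.
  - Acid-catalysed cyclodehydration (p-TsOH·H2O, toluene, 90 °C) gives 2-[3,5-bis(benzyloxy)-4-methoxyphenyl]-5,7-dihydroxy-4H-chromen-4-one F2.
  - Dibromination of the phloroglucinol-type ring A with N-bromosuccinimide (2 equiv, DMF, 0 °C) gives 2-[3,5-bis(benzyloxy)-4-methoxyphenyl]-6,8-dibromo-5,7-dihydroxy-4H-chromen-4-one F3.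
  - Copper-mediated methoxylation (NaOMe, CuBr, DMF/MeOH, 110 °C) replaces both bromides and delivers 11.
  - This fallback gives up the ring A construction and installs the two methoxy groups late on a conventional 5,7-dihydroxyflavone.

**Step 5.**
- What may go wrong: O-acylation or over-acylation of the magnesium enolate, since the diketone product is more acidic than 6. The enolate of 6 may also condense with the dithioacetal of a second molecule, and ring closure may be slow or misdirected.
- Fallback (from 4, rejoining at 8 through 7): the bond made is changed from C2–C3 to C3–C4 and the roles are reversed.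
  - 4 is converted with Me2CuLi (THF, −78 °C) into 1-[3,5-bis(benzyloxy)-4-methoxyphenyl]ethanone F4.
  - Purchasable dimethyl 2-[bis(methylsulfanyl)methylidene]propanedioate is mono-saponified (KOH, 1 equiv, MeOH, rt) to 2-(methoxycarbonyl)-3,3-bis(methylsulfanyl)prop-2-enoic acid F5.
  - F5 is converted with (COCl)2 and catalytic DMF into methyl 2-(chlorocarbonyl)-3,3-bis(methylsulfanyl)prop-2-enoate F6.
  - Soft-enolization acylation of the simple aryl methyl ketone F4 with F6 (MgBr2·OEt2, i-Pr2NEt, CH2Cl2) gives 7, which is cyclized as in step 5 to 8.
  - In this order the ketene dithioacetal is never exposed to its own enolate.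

**Step 7.**
- What may go wrong: poisoning of the palladium surface by sulfur traces carried over from step 6, or over-reduction of the C2=C3 bond on prolonged exposure.
- Fallback (from 11, rejoining at 12): non-reductive Lewis-acid debenzylation with BCl3 and pentamethylbenzene as cation scavenger (CH2Cl2, −78 °C). At this temperature benzyl aryl ethers should be cleaved much faster than methyl aryl ethers. No new intermediate is formed.

## Further compounds

F1 | step 6 | 1-[3,5-bis(benzyloxy)-4-methoxyphenyl]-3-(2,4,6-trihydroxyphenyl)propane-1,3-dione | COc1c(OCc2ccccc2)cc(C(=O)CC(=O)c2c(O)cc(O)cc2O)cc1OCc1ccccc1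
F2 | step 6 | 2-[3,5-bis(benzyloxy)-4-methoxyphenyl]-5,7-dihydroxy-4H-chromen-4-one | COc1c(OCc2ccccc2)cc(-c2cc(=O)c3c(O)cc(O)cc3o2)cc1OCc1ccccc1
F3 | step 6 | 2-[3,5-bis(benzyloxy)-4-methoxyphenyl]-6,8-dibromo-5,7-dihydroxy-4H-chromen-4-one | COc1c(OCc2ccccc2)cc(-c2cc(=O)c3c(O)c(Br)c(O)c(Br)c3o2)cc1OCc1ccccc1
F4 | step 5 | 1-[3,5-bis(benzyloxy)-4-methoxyphenyl]ethanone | CC(=O)c1cc(OCc2ccccc2)c(OC)c(OCc2ccccc2)c1
F5 | step 5 | 2-(methoxycarbonyl)-3,3-bis(methylsulfanyl)prop-2-enoic acid | COC(=O)C(C(=O)O)=C(SC)SC
F6 | step 5 | methyl 2-(chlorocarbonyl)-3,3-bis(methylsulfanyl)prop-2-enoate | COC(=O)C(C(Cl)=O)=C(SC)SC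
F0 | step 7 | none | none
A1 | alternative 1 | 1-[4,6-bis(benzyloxy)-2-hydroxy-3,5-dimethoxyphenyl]ethanone | CC(=O)c1c(O)c(OC)c(OCc2ccccc2)c(OC)c1OCc1ccccc1
A2 | alternative 1 | 1-[4,6-bis(benzyloxy)-2-hydroxy-3,5-dimethoxyphenyl]-3-[3,5-bis(benzyloxy)-4-methoxyphenyl]propane-1,3-dione | COc1c(OCc2ccccc2)cc(C(=O)CC(=O)c2c(O)c(OC)c(OCc3ccccc3)c(OC)c2OCc2ccccc2)cc1OCc1ccccc1
A3 | alternative 2 | 4-{6-[3,5-bis(benzyloxy)-4-methoxyphenyl]-4-oxo-4H-pyran-2-yl}-4-hydroxy-2,3-dimethoxycyclobut-2-en-1-one (racemic) | COC1=C(OC)C(O)(C2=CC(=O)C=C(c3cc(OCc4ccccc4)c(OC)c(OCc4ccccc4)c3)O2)C1=O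
A4 | alternative 2 | 2-[3,5-bis(benzyloxy)-4-methoxyphenyl]-5,8-dihydroxy-6,7-dimethoxy-4H-chromen-4-one | COc1c(OCc2ccccc2)cc(-c2cc(=O)c3c(O)c(OC)c(OC)c(O)c3o2)cc1OCc1ccccc1
A5 | alternative 3 | 3,5-bis(benzyloxy)-2,4-dimethoxy-6-(trimethylsilyl)phenyl trifluoromethanesulfonate | C[Si](C)(C)c1c(OCc2ccccc2)c(OC)c(OCc2ccccc2)c(OC)c1OS(=O)(=O)C(F)(F)F
A6 | alternative 3 | methyl 3-[3,5-bis(benzyloxy)-4-methoxyphenyl]-3-oxopropanoate | COC(=O)CC(=O)c1cc(OCc2ccccc2)c(OC)c(OCc2ccccc2)c1
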